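At the reading, 5.0 min after the start, I want two fractions out of this flask.

electrophile 0.40 M; free base 0.120 M; gas 110 mM (held); time 5.0 min

    acid set free + free base ⇌ salt of the base, settled at all times (K1 = 4.05 × 10⁵ L mol⁻¹)
    free base ⇌ dormant form (K2 = 78, k2 = 0.00358 s⁻¹)
    nucleophile + acid set free ⇌ protonated nucleophile, settled at all times (K3 = 46000 L mol⁻¹)
    gas ⇌ nucleophile, rate k4*(csat - [nucleophile]) (k4 = 1.08 s⁻¹, csat = 110 mM)
    electrophile + nucleophile → acid set free + target (k5 = 0.0847 L mol⁻¹ s⁻¹)

- at the start none of nucleophile is dissolved
- run time (flask): 5.0 min

- part of the electrophile that has reacted at 5.0 min
- share of the unused nucleophile that is free and not bound as protonated nucleophile, at 5.0 min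

With a held gas and good stirring, the bench rule says that dissolved nucleophile stands at saturation, so I freeze it there, and the electrophile then falls pseudo-first-order. Its pace comes to 0.559 min⁻¹; I call this the held pace, the rate constant of step 5 times the saturation concentration. On this rule the fraction of electrophile left at the reading is the exponential of minus pace times time, 6.11%, so the rule gives 93.9% reacted.

The rule stops working where the electrophile draws nucleophile away faster than the gas restores it, so I compare the two with a ratio, the draw, which is step 5's constant times the electrophile charge over the transfer coefficient. In this flask it is 0.0314, so at the charged electrophile transfer is much faster than consumption. With the electrophile at its charge, I reckon free nucleophile to stand below saturation by a factor of one plus the draw. If I charge that full dip to the pace for the whole run, my reckoning leaves 6.65%, and I commit to that figure.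

For the second fraction, free base binds acid more strongly than the nucleophile does, so I assume that its full charge takes up acid and that the remaining acid goes onto nucleophile. With nucleophile at saturation, that gives a free share of 30.3%. I hold this as a high figure, since dormant form binds no acid in the scheme, and the forward half-life of free base by step 2 alone is 3.2 min, shorter than the time.

The forecast says 93.6% reacted and a free share of 28.6%, on the ground that “free nucleophile stays near saturation”.

This flask gives 93.5% reacted and a free share of 28.5%. Its nucleophile stands at 0.106 M at 0.500 min, which is 96.6% of saturation. I now use the held pace on the neighbour flask charged with 1.0 M of electrophile, where the draw rises to 0.0784. The pace, lowered by that dip, leaves 7.49% of the electrophile by my reckoning, and that neighbour flask holds 7.1% of its charge.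

The numbers were chosen freely; the run is a simulation.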